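Late in its run, the slope read for free monomer was steeper in theta, at 1.22 min⁻¹, than in beta, at 0.702 min⁻¹, though both had the same initiator charge. These are late slopes of minus the logarithm of the fraction left, and I took such a slope to count living chains.

| flask | free monomer | initiator | remark | time |
|---|---|---|---|---|
| beta | 0.14 M | 2.7 mM | run made earlier |  |
| theta | 0.54 M | 2.7 mM | run made earlier |  |
| delta | 0.27 M | 4.1 mM | run made earlier |  |
| south-east | 0.27 M | 2.7 mM |  | 2.5 min |
| north | 0.27 M | 2.7 mM |  | 0.80 min |

| run | time / min | monomer in chains / % |
|---|---|---|
| beta | 0.500 | 12.0 |
| beta | 1.00 | 35.1 |
| beta | 1.50 | 53.8 |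
| beta | 2.00 | 67.8 |
| beta | 2.50 | 77.1 |
| theta | 0.200 | 8.2 |
| theta | 0.667 | 41.7 |
| theta | 1.33 | 71.6 |
| theta | 2.00 | 87.5 |
| theta | 2.50 | 95.4 |
| delta | 0.500 | 26.8 |
| delta | 1.00 | 58.5 |
| delta | 1.50 | 76.8 |
| delta | 2.00 | 89.0 |
| delta | 2.50 | 92.6 |

(readings scatter by 1 percentage point)

- the average divides the monomer in chains by the number of chains begun, living and dead together
- the earlier runs do not show the number of chains; that part of a forecast is a guess

1. which of the two ends with the longer chains by the average number of monomer units in a chain (chains begun, living or dead) ("neither" if they lie within 10%) (south-east / north / neither)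
2. average number of monomer units in a chain (chains begun, living or dead) at the end, south-east
3. average number of monomer units in a chain (chains begun, living or dead) at the end, north

I read the runs in order of free monomer per initiator charged. Beta, at 51.9, had 0.573 of theta's slope per initiator. Delta, at 65.9, with slope 1.14 min⁻¹, had 0.614. Theta, at 200, I counted as whole. So the slope per initiator read off these runs rose with this ratio.

South-east and north share a ratio of 100. Interpolating between delta and theta on a logarithmic scale, I got a chain share (initiator efficiency), the part of the charged initiator that stands as chains once started, of 0.759. Length is then the fraction reacted times the ratio, divided by that share.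

Theta's straight line, run back, gave a lag of 0.302 min. With slope 0.930 min⁻¹, I reckoned south-east at 87.1% reacted and length 115. I reckoned north at 37.1% reacted, with 92.9% of its chains begun, and length 52.5.

The forecast also chose south-east, but with 80 and 36, shorter than mine: “Chain count assumes one chain per initiator; this is a guess.”

The flask gave south-east, with 121 there and 60.6 in north.

    2 initiator → spent initiator (k = 4.40 M⁻¹ s⁻¹)
    free monomer + living end → monomer in chains + living end, rate k2*[living end]*[free monomer] (k = 8.40 M⁻¹ s⁻¹)
    free monomer + initiator → living end + monomer in chains (k = 0.140 M⁻¹ s⁻¹)

In south-east at 2.50 min, living ends stood for 72.3% of the charged initiator, spent initiator took 24.1%, and 3.63% remained. My chain share on south-east's 87.7% monomer in chains gives 116. On north left until 2.00 min, with 79.9% monomer in chains, it gives 105, and that flask stood at 112.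

The earlier runs and the new flask come from a simulation for substances that don't exist.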